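The constants of the steps were hidden, so I reckoned from a quantity that needs none of them.

| flask | substrate | other conformer | remark | time |
|---|---|---|---|---|
| teal | 2 M | 0.12 equiv | run made earlier |  |
| grey | 2 M | 0.19 equiv | run made earlier |  |
| ochre | 3 M | 0.25 equiv | run made earlier |  |
| flask | 2.0 M | 0.250 equiv |  | 15 d |

| run | time / d | target / % |
|---|---|---|
| teal | 0.104 | 47 |
| teal | 0.333 | 65 |
| teal | 1.04 | 57 |
| teal | 3.00 | 56 |
| teal | 10.0 | 55 |
| grey | 0.104 | 42 |
| grey | 0.333 | 64 |
| grey | 1.04 | 56 |
| grey | 3.00 | 55 |
| grey | 10.0 | 57 |
| ochre | 0.104 | 44 |
| ochre | 0.333 | 64 |
| ochre | 1.04 | 58 |
| ochre | 3.00 | 56 |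
| ochre | 10.0 | 57 |

(standard deviation of a reading: 1.5 percentage points)

- the earlier runs were read with a standard deviation of 1.5 percentage points
- steps thought possible: substrate <-> other conformer; substrate -> target; other conformer -> isomer of the product; target <-> isomer of the product

1. the best time, 15 d at the latest, for target
2. the amount of target, in percent of the substrate and other conformer together charged, at that time
3. earliest time at which at least nineteen twentieths of that best amount are there, in d
4. latest time at which they still are, in d

At 10.0 d the teal, grey and ochre runs average 56.3% target, each reading carrying 1.5 percentage points. This is the plateau share, the part of the charge standing as target once the readings stop moving, which I read as thermodynamic control. I took the even split between target and isomer of the product as the zero of the scale, so the plateau share stands 6.3 points above it. At 0.333 d the same runs average 64.3%, and the level that the window asks for on that reading, 61.1%, is more than the plateau share, so I expected this flask's window to shut.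

The forecast gave 64% at 0.34 d, with a window from 0.21 d to 0.59 d: “The plateau lies below this level, so the window closes.”

The flask gave 63.9% at 0.390 d, with a window from 0.245 d to 0.690 d.

    substrate ⇌ other conformer (K = 0.0572, k = 0.0414 h⁻¹)
    substrate → target (k = 0.297 h⁻¹)
    other conformer → isomer of the product (k = 2.26 h⁻¹)
    target ⇌ isomer of the product (K = 0.818, k = 0.0478 h⁻¹)

The largest single effect on the peak that I can name is the step between target and isomer of the product: this flask without it peaks at 76.7%, not 63.9%. Its relaxation half-life, 0.272 d, is short against the 15 d allowed. In this flask the plateau share lies below the level of 60.7%. The neighbour charged with 1.00 equiv of other conformer peaks at 56.8%, so its level of 54.0% lies below the plateau share, and at 15.0 d that neighbour holds 55.0% target.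

The runs stem from a simulated flask with made-up constants, and the scatter is random.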